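Numbering: the stilbene units are a, b and c; C7/C8 are the former alkene carbons and C9–C14 the resorcinol ring of each unit. Ring A: C9a bears C8a, C10a bears C8b, C11a the first furan oxygen, C13a a free oxygen. Ring B: C9b bears C8b, C10b bears C7a, C11b the second furan oxygen, C12b bears C8c, C13b a free oxygen.
Retrosynthesis: C11b–O and C12b–C8c are cut together, giving an aryne across C11b–C12b of the tetracyclic core and the (S,S)-epoxide of a protected resveratrol. The core is then cut at C7a–aryl (aryl addition), C10b–C7a (Friedel–Crafts acylation, seven-membered ring), C9a–C8a (ester enolate arylation) and C7b–C8b (carbene C–H insertion).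
Forward: benzophenone → ring-A dihydrofuran → acetic acid arm → seven-membered ketone → unmasking of the C11b oxygen → aryl addition and dehydration → 2-silylaryl triflate at C12b/C11b → aryne–epoxide annulation → deprotection.
Enabling feature: the C11b–C12b bond of ring B lies next to the C13b oxygen, so an aryne there takes an oxygen nucleophile at C11b and carries the anion at C12b, and the O–C7c–C8c unit maps onto a stilbene oxide. Helpers: the C7a ketone (tells the C11b methoxy from the C13b methoxy, then becomes the alkene), SiMe3/OTf on C12b/C11b (aryne), and OTf on the C7c aryl (steers the C–O cleavage, then becomes the phenol).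
Stereochemistry: C8b comes from a chiral dirhodium carboxylate in the C–H insertion and C7b from acid equilibration to trans. C7c comes from the Shi epoxidation and C8c is relayed from it in the key step; the two halves are joined as single enantiomers.

Key step: step 15

Assumptions: the enantiomer of the Shi ketone (the L-fructose-derived ketone) is taken as commercially available, and in step 6 the dirhodium catalyst is defined as the antipode that leads to the (8bS) series.

**Step 1**
Reactants: 1 pterostilbene, (E)-4-(3,5-dimethoxystyryl)phenol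
Product: 2 4-[(E)-2-(3,5-dimethoxyphenyl)ethenyl]phenyl trifluoromethanesulfonate
Conditions: Tf2O, pyridine, CH2Cl2, 0 °C
Reagents that add atoms: trifluoromethanesulfonic anhydride, O=S(=O)(OS(=O)(=O)C(F)(F)F)C(F)(F)F
Why: O-sulfonylation of the only free phenol should be clean, and the triflate masks this phenol as an electron-poor group that later steers the epoxide opening and makes the stilbene oxide stable to handling.

**Step 2**
Reactants: 2 4-[(E)-2-(3,5-dimethoxyphenyl)ethenyl]phenyl trifluoromethanesulfonate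
Product: 3 4-[(2S,3S)-3-(3,5-dimethoxyphenyl)oxiran-2-yl]phenyl trifluoromethanesulfonate (trans)
Conditions: ent-Shi ketone (30 mol %), Oxone (2KHSO5·KHSO4·K2SO4), K2CO3, Bu4NHSO4, MeCN/CH2(OMe)2, aq. Na2B4O7/Na2EDTA buffer, 0 °C
Reagents that add atoms: Oxone, active component potassium peroxymonosulfate, [K+].[O-]S(=O)(=O)OO
Why: Shi epoxidation of a trans-stilbene by the chiral dioxirane (spiro transition state) should give the trans-epoxide, and the L-fructose-derived ketone is the antipode expected to deliver the (S,S) isomer.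

**Step 3**
Reactants: 4 1-bromo-3,5-dimethoxybenzene; 5 3,5-dimethoxybenzoyl chloride
Product: 7 (2-bromo-6-hydroxy-4-methoxyphenyl)(3,5-dimethoxyphenyl)methanone, via dimethyl ether ketone 6 (not isolated)
Conditions: AlCl3 (3 equiv), CH2Cl2, 0 → 40 °C; aq. HCl
Reagents that add atoms: none
Why: Friedel–Crafts acylation should enter next to bromine (para to one methoxy, ortho to the other), and the aluminium chelate of the new ketone then cleaves only the methoxy group ortho to the carbonyl.

**Step 4**
Reactants: 7 (2-bromo-6-hydroxy-4-methoxyphenyl)(3,5-dimethoxyphenyl)methanone; 8 4-methoxybenzyl chloride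
Product: 9 {2-bromo-4-methoxy-6-[(4-methoxybenzyl)oxy]phenyl}(3,5-dimethoxyphenyl)methanone
Conditions: K2CO3, KI (cat.), DMF, 60 °C
Reagents that add atoms: none
Why: Williamson etherification of the phenol installs the benzylic CH2 that becomes C7b with its 4-methoxyphenyl group.

**Step 5**
Reactants: 9 {2-bromo-4-methoxy-6-[(4-methoxybenzyl)oxy]phenyl}(3,5-dimethoxyphenyl)methanone
Product: 10 hydrazone of 9
Conditions: N2H4·H2O (excess), AcOH (cat.), n-BuOH, 120 °C
Reagents that add atoms: hydrazine (used as the hydrate), NN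
Why: condensation of the hindered diaryl ketone with excess hydrazine under forcing conditions should give the hydrazone, the aryl bromide and ethers being inert.

**Step 6**
Reactants: 10 hydrazone of 9
Product: 12 (2R,3S)-4-bromo-3-(3,5-dimethoxyphenyl)-6-methoxy-2-(4-methoxyphenyl)-2,3-dihydro-1-benzofuran (cis), via diazo compound 11 (not isolated)
Conditions: MnO2, CH2Cl2, rt, filtration; then Rh2(PTAD)4 (1 mol %, antipode that gives the (2R,3S) product), CH2Cl2, 0 °C
Reagents that add atoms: none
Why: oxidation gives the diaryl diazo compound, whose dirhodium carbene inserts into the ether benzylic C–H bond through a five-membered transition state (donor/donor carbene C–H insertion), the chiral carboxylate ligands setting C8b and the cis relation to C7b.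

**Step 7**
Reactants: 12 cis-bromide; 13 (2-tert-butoxy-2-oxoethyl)zinc bromide
Product: 14 tert-butyl [(2R,3S)-3-(3,5-dimethoxyphenyl)-6-methoxy-2-(4-methoxyphenyl)-2,3-dihydro-1-benzofuran-4-yl]acetate (cis)
Conditions: Pd(dba)2 (3 mol %), P(t-Bu)3 (3 mol %), THF, rt → 50 °C
Reagents that add atoms: none
Why: palladium-catalysed coupling of the aryl bromide with the Reformatsky reagent (ester enolate arylation) runs without strong base, so the C8b hydrogen and the furan ring are not endangered.

**Step 8**
Reactants: 14 cis tert-butyl ester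
Product: 16 [(2S,3S)-3-(3,5-dimethoxyphenyl)-6-methoxy-2-(4-methoxyphenyl)-2,3-dihydro-1-benzofuran-4-yl]acetic acid (trans), via cis acid 15 (not isolated)
Conditions: CF3CO2H/CH2Cl2 (1:4), 0 °C → rt
Reagents that add atoms: none
Why: acidolysis removes the tert-butyl ester as 2-methylpropene, and the same acid reversibly ionises the 4-methoxybenzylic C7b–O bond, which recloses to the more stable trans ring while C8b is untouched.

**Step 9**
Reactants: 16 trans acid
Product: 18 (7bS,8bS) tetracyclic ketone (C7a=O; CH2 at C8a; methoxy on C13a C11b C13b; 4-methoxyphenyl on C7b), via mixed anhydride 17 (not isolated)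
Conditions: (CF3CO)2O (2 equiv), CH2Cl2, 0 °C → rt
Reagents that add atoms: none
Why: intramolecular Friedel–Crafts acylation through the mixed trifluoroacetic anhydride closes the seven-membered ring onto the 3,5-dimethoxyphenyl ring, whose two ortho positions are equivalent.

**Step 10**
Reactants: 18 tetracyclic ketone
Product: 19 (7bS,8bS) tetracyclic hydroxy ketone (free OH on C11b)
Conditions: BCl3 (1.5 equiv), CH2Cl2, −78 → −20 °C; aq. NaHCO3
Reagents that add atoms: none
Why: chelation-controlled demethylation cleaves only the C11b methoxy group, the one ortho to the C7a carbonyl (six-membered boron chelate), so C11b is told apart from C13b and the other three methyl ethers stay.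

**Step 11**
Reactants: 19 tetracyclic hydroxy ketone; 20 4-methoxyphenylmagnesium bromide
Product: 22 (7bS,8bS) core phenol (C7a(4-methoxyphenyl)=C8a; OH on C11b), via carbinol 21 (not isolated)
Conditions: 20 (4 equiv), CeCl3 (4 equiv), THF, −78 → 0 °C; aq. NH4Cl; then TsOH·H2O (5 mol %), toluene, 40 °C
Reagents that add atoms: none
Why: the organocerium reagent should add to the enolisable benzylic ketone rather than deprotonate it, and the tertiary bis-benzylic carbinol loses water under mild acid toward C8a, the only carbon with β-hydrogens.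

**Step 12**
Reactants: 22 core phenol
Product: 23 C11b N-isopropylcarbamate of 22
Conditions: i-PrN=C=O, Et3N (cat.), CH2Cl2, rt
Reagents that add atoms: isopropyl isocyanate, CC(C)N=C=O
Why: carbamoylation turns the C11b phenol into a strong ortho-directing group that can later be removed under mild base.

**Step 13**
Reactants: 23 C11b N-isopropylcarbamate
Product: 26 C12b-trimethylsilyl C11b N-isopropylcarbamate, via N-silyl carbamate 24 (not isolated), via N-silyl C-silyl carbamate 25 (not isolated)
Conditions: t-BuMe2SiOTf, TMEDA, Et2O, 0 °C; n-BuLi, TMEDA, −78 °C; Me3SiCl, −78 °C → rt; aq. NaHSO4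
Reagents that add atoms: chlorotrimethylsilane, C[Si](C)(C)Cl
Why: directed ortho-metalation of the N-silylated carbamate should occur at C12b, the only free position ortho to the carbamate and flanked by two oxygens, at a temperature where complex-induced lithiation outruns attack on the alkene or the C8b hydrogen.

**Step 14**
Reactants: 26 C12b-trimethylsilyl C11b N-isopropylcarbamate
Product: 28 C12b-trimethylsilyl C11b triflate (aryne precursor), via silyl phenol 27 (not isolated)
Conditions: Et2NH, DBU, MeCN, 40 °C; then PhNTf2, rt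
Reagents that add atoms: N-phenylbis(trifluoromethanesulfonimide), O=S(=O)(N(c1ccccc1)S(=O)(=O)C(F)(F)F)C(F)(F)F
Why: base-induced elimination of the N–H carbamate (isocyanate trapped by the amine) frees the phenoxide, which is triflated in the same flask to give the 2-silylaryl triflate.

**Step 15**
Reactants: 28 C12b-trimethylsilyl C11b triflate; 3 (S,S)-epoxide
Product: 30 hexamethyl ether mono-triflate of the target, via aryne 29 (not isolated)
Conditions: CsF (3 equiv), 3 (3 equiv), MeCN/toluene (1:1), 25 → 40 °C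
Reagents that add atoms: none
Why: Proposed new method: fluoride removes the silyl group of 28 and triflate leaves to give aryne 29 across C11b–C12b; the epoxide oxygen of 3 adds to C11b, the O-aryl oxiranium opens at C8c to a benzylic cation, and the aryl anion at C12b collapses on it, so C11b–O and C12b–C8c form in one operation (formal insertion of the aryne into the C8c–O bond). The closest known reaction type is the insertion of arynes from 2-silylaryl triflates into the benzylic C–O bond of styrene oxides to give 2,3-dihydrobenzofurans; a trans-diaryl epoxide with two different benzylic carbons on an aryne of this size is without precedent. The dihydrofuran ring closes by anion–cation recombination within the zwitterion (C-arylation of the benzylic cation by the ortho aryl anion to a five-membered ring; a concerted 5-endo-tet displacement is geometrically excluded). C7c is not touched, so its configuration is that set by the Shi epoxidation; C8c is set in the closure, where least-motion collapse on the face the oxygen has left and the preference of the two aryl groups to stand trans on the forming ring both lead to the trans (7cR,8cR) ring. Two selectivities are needed: oxygen must enter at C11b and not C12b, which the inductive polarisation and distortion of the aryne by the C13b methoxy group should secure, and C8c–O must break and not C7c–O, which the electron-poor 4-triflyloxyphenyl group on C7c should secure by disfavouring a cation there while the 3,5-dimethoxyphenyl group on C8c tolerates one. Excess epoxide in a non-protic medium is meant to outrun protonation of the aryl anion and fluoride addition to the aryne.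

**Step 16**
Reactants: 30 hexamethyl ether mono-triflate
Product: 31 hexamethyl ether of the target with free 4-hydroxyphenyl on C7c
Conditions: Et4NOH (aq., 1.5 equiv), 1,4-dioxane, rt
Reagents that add atoms: none
Why: hydroxide attacks the sulfur of the aryl triflate (S–O cleavage) and releases the phenol at room temperature without touching the methyl ethers or the stereocentres.

**Step 17**
Reactants: 31 hexamethyl ether
Product: 32 target, (7bS,8bS,7cR,8cR)
Conditions: BBr3 (12 equiv), CH2Cl2, −78 → 0 °C; MeOH, then aq. NaHCO3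
Reagents that add atoms: none
Why: boron tribromide should cleave the six aryl methyl ethers, and because both dihydrofurans are already the trans isomers, any reversible ionisation at C7b or C7c should return the same configuration.

**Compound list**
1 | pterostilbene, (E)-4-(3,5-dimethoxystyryl)phenol | COc1cc(/C=C/c2ccc(O)cc2)cc(OC)c1 | starting material
2 | 4-[(E)-2-(3,5-dimethoxyphenyl)ethenyl]phenyl trifluoromethanesulfonate | COc1cc(/C=C/c2ccc(OS(=O)(=O)C(F)(F)F)cc2)cc(OC)c1 | intermediate
3 | 4-[(2S,3S)-3-(3,5-dimethoxyphenyl)oxiran-2-yl]phenyl trifluoromethanesulfonate | O1[C@@H](c2ccc(OS(=O)(=O)C(F)(F)F)cc2)[C@@H]1c3cc(OC)cc(OC)c3 | intermediate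
4 | 1-bromo-3,5-dimethoxybenzene | COc1cc(Br)cc(OC)c1 | starting material
5 | 3,5-dimethoxybenzoyl chloride | COc1cc(cc(OC)c1)C(Cl)=O | starting material
6 | (2-bromo-4,6-dimethoxyphenyl)(3,5-dimethoxyphenyl)methanone | COc1cc(OC)c(C(=O)c2cc(OC)cc(OC)c2)c(Br)c1 | intermediate
7 | (2-bromo-6-hydroxy-4-methoxyphenyl)(3,5-dimethoxyphenyl)methanone | COc1cc(O)c(C(=O)c2cc(OC)cc(OC)c2)c(Br)c1 | intermediate
8 | 4-methoxybenzyl chloride | COc1ccc(CCl)cc1 | starting material
9 | {2-bromo-4-methoxy-6-[(4-methoxybenzyl)oxy]phenyl}(3,5-dimethoxyphenyl)methanone | COc1ccc(COc2cc(OC)cc(Br)c2C(=O)c2cc(OC)cc(OC)c2)cc1 | intermediate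
10 | hydrazone of 9 | COc1ccc(COc2cc(OC)cc(Br)c2C(=NN)c2cc(OC)cc(OC)c2)cc1 | intermediate
11 | 1-bromo-2-[diazo(3,5-dimethoxyphenyl)methyl]-5-methoxy-3-[(4-methoxybenzyl)oxy]benzene | COc1ccc(COc2cc(OC)cc(Br)c2C(=[N+]=[N-])c2cc(OC)cc(OC)c2)cc1 | intermediate
12 | (2R,3S)-4-bromo-3-(3,5-dimethoxyphenyl)-6-methoxy-2-(4-methoxyphenyl)-2,3-dihydro-1-benzofuran (cis) | Brc1cc(OC)cc2c1[C@H](c1cc(OC)cc(OC)c1)[C@H](c1ccc(OC)cc1)O2 | intermediate
13 | (2-tert-butoxy-2-oxoethyl)zinc bromide | CC(C)(C)OC(=O)C[Zn]Br | starting material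
14 | tert-butyl [(2R,3S)-3-(3,5-dimethoxyphenyl)-6-methoxy-2-(4-methoxyphenyl)-2,3-dihydro-1-benzofuran-4-yl]acetate (cis) | CC(C)(C)OC(=O)Cc1cc(OC)cc2c1[C@H](c1cc(OC)cc(OC)c1)[C@H](c1ccc(OC)cc1)O2 | intermediate
15 | [(2R,3S)-3-(3,5-dimethoxyphenyl)-6-methoxy-2-(4-methoxyphenyl)-2,3-dihydro-1-benzofuran-4-yl]acetic acid (cis) | OC(=O)Cc1cc(OC)cc2c1[C@H](c1cc(OC)cc(OC)c1)[C@H](c1ccc(OC)cc1)O2 | intermediate
16 | [(2S,3S)-3-(3,5-dimethoxyphenyl)-6-methoxy-2-(4-methoxyphenyl)-2,3-dihydro-1-benzofuran-4-yl]acetic acid (trans) | OC(=O)Cc1cc(OC)cc2c1[C@H](c1cc(OC)cc(OC)c1)[C@@H](c1ccc(OC)cc1)O2 | intermediate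
17 | mixed anhydride of 16 with trifluoroacetic acid | O=C(Cc1cc(OC)cc2c1[C@H](c1cc(OC)cc(OC)c1)[C@@H](c1ccc(OC)cc1)O2)OC(=O)C(F)(F)F | intermediate
18 | (7bS,8bS) tetracyclic ketone: seven-membered ring C9a–C8a(H2)–C7a(=O)–C10b–C9b–C8b–C10a; methoxy on C13a, C11b, C13b; trans-dihydrofuran C11a–O–C7b(4-methoxyphenyl)–C8b–C10a | O=C2Cc3cc(OC)cc4c3[C@H](c3cc(OC)cc(OC)c32)[C@@H](c2ccc(OC)cc2)O4 | intermediate
19 | (7bS,8bS) tetracyclic hydroxy ketone: as 18 with free OH on C11b | O=C2Cc3cc(OC)cc4c3[C@H](c3cc(OC)cc(O)c32)[C@@H](c2ccc(OC)cc2)O4 | intermediate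
20 | 4-methoxyphenylmagnesium bromide | COc1ccc([Mg]Br)cc1 | starting material
21 | tertiary carbinol: as 19 with C7a(OH)(4-methoxyphenyl), mixture at C7a | COc1ccc(cc1)C2(O)Cc3cc(OC)cc4c3[C@H](c3cc(OC)cc(O)c32)[C@@H](c2ccc(OC)cc2)O4 | intermediate
22 | (7bS,8bS) core phenol: C7a(4-methoxyphenyl)=C8a; OH on C11b; methoxy on C13a, C13b | COc1ccc(cc1)C2=Cc3cc(OC)cc4c3[C@H](c3cc(OC)cc(O)c32)[C@@H](c2ccc(OC)cc2)O4 | intermediate
23 | C11b N-isopropylcarbamate of 22 | COc1ccc(cc1)C2=Cc3cc(OC)cc4c3[C@H](c3cc(OC)cc(OC(=O)NC(C)C)c32)[C@@H](c2ccc(OC)cc2)O4 | intermediate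
24 | N-(tert-butyldimethylsilyl) derivative of 23 | COc1ccc(cc1)C2=Cc3cc(OC)cc4c3[C@H](c3cc(OC)cc(OC(=O)N(C(C)C)[Si](C)(C)C(C)(C)C)c32)[C@@H](c2ccc(OC)cc2)O4 | intermediate
25 | C12b-trimethylsilyl derivative of 24 | COc1ccc(cc1)C2=Cc3cc(OC)cc4c3[C@H](c3cc(OC)c([Si](C)(C)C)c(OC(=O)N(C(C)C)[Si](C)(C)C(C)(C)C)c32)[C@@H](c2ccc(OC)cc2)O4 | intermediate
26 | C12b-trimethylsilyl C11b N-isopropylcarbamate | COc1ccc(cc1)C2=Cc3cc(OC)cc4c3[C@H](c3cc(OC)c([Si](C)(C)C)c(OC(=O)NC(C)C)c32)[C@@H](c2ccc(OC)cc2)O4 | intermediate
27 | C12b-trimethylsilyl C11b phenol | COc1ccc(cc1)C2=Cc3cc(OC)cc4c3[C@H](c3cc(OC)c([Si](C)(C)C)c(O)c32)[C@@H](c2ccc(OC)cc2)O4 | intermediate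
28 | C12b-trimethylsilyl C11b trifluoromethanesulfonate (aryne precursor) | COc1ccc(cc1)C2=Cc3cc(OC)cc4c3[C@H](c3cc(OC)c([Si](C)(C)C)c(OS(=O)(=O)C(F)(F)F)c32)[C@@H](c2ccc(OC)cc2)O4 | intermediate
29 | aryne of the core across C11b–C12b | COc1ccc(cc1)C2=Cc3cc(OC)cc4c3[C@H](C3C=C(OC)C#CC=32)[C@@H](c2ccc(OC)cc2)O4 | intermediate
30 | (7bS,8bS,7cR,8cR) hexamethyl ether of the target with a triflate on the C7c aryl | COc1ccc(cc1)C2=Cc3cc(OC)cc4c3[C@H](c3cc(OC)c5c(c32)O[C@@H](c2ccc(OS(=O)(=O)C(F)(F)F)cc2)[C@@H]5c2cc(OC)cc(OC)c2)[C@@H](c2ccc(OC)cc2)O4 | intermediate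
31 | (7bS,8bS,7cR,8cR) hexamethyl ether of the target with free 4-hydroxyphenyl on C7c | COc1ccc(cc1)C2=Cc3cc(OC)cc4c3[C@H](c3cc(OC)c5c(c32)O[C@@H](c2ccc(O)cc2)[C@@H]5c2cc(OC)cc(OC)c2)[C@@H](c2ccc(OC)cc2)O4 | intermediate
32 | CNP0325907.1, (7bS,8bS,7cR,8cR) | Oc1ccc(C2=Cc3cc(O)cc4c3[C@H](c3cc(O)c5c(c32)O[C@@H](c2ccc(O)cc2)[C@@H]5c2cc(O)cc(O)c2)[C@@H](c2ccc(O)cc2)O4)cc1 | target

**Step count and risks**
Total: 17 steps. Longest linear sequence: 15 steps (steps 3 to 17, from 4 and 5 to 32); the epoxide branch is 2 steps.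

Step 15. The O-aryl oxiranium may open at C7c instead of C8c, or lose its way by hydride shift or protonation of the aryl anion before the ring closes; fluoride may also consume the aryne. The fallback builds the same ring stepwise by known reactions, sets out from carbamate 23 and comes back at the target 32. Compound 23 is N-silylated and lithiated at C12b as in step 13, and the aryllithium is acylated with N-methoxy-N-methyl-3,5-dimethoxybenzamide (CON(C)C(=O)c1cc(OC)cc(OC)c1) to give the C12b-aroyl carbamate F1. Et2NH/DBU frees the C11b hydroxy ketone F2, and 4-methoxybenzyl chloride 8 with K2CO3 gives the 4-methoxybenzyl ether F3. Hydrazine gives the hydrazone F4 and MnO2 the diazo compound F5. The dirhodium PTAD catalyst of the antipode that sets (8cR) then inserts the carbene into the benzylic C–H bond to give the cis-dihydrofuran heptamethyl ether F6. BBr3 removes the seven methyl groups with acid equilibration of C7c to trans and should give 32.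

Step 6. Facial discrimination by the chiral dirhodium carboxylate may be poor because the carbene carbon carries an aryl ring with two ortho substituents, and azine formation may compete. The fallback replaces catalyst control by resolution, sets out from hydrazone 10 and comes back at 12. Oxidation with MnO2 and carbene insertion with achiral Rh2(OAc)4 would give the racemic cis-bromide F7, which is separated by preparative chromatography on a chiral stationary phase (supercritical CO2/MeOH) to give 12.

Step 11. The aryl metal reagent may enolise the benzylic ketone, or fail to add to a carbonyl deactivated by the neighbouring phenoxide. The fallback makes the C7a–aryl bond by cross-coupling, sets out from 19 and comes back at 22. KN(SiMe3)2 (2.2 equiv) and PhNTf2 (2.2 equiv) would give the enol/aryl bis(triflate) F8. Suzuki–Miyaura coupling of the more reactive alkenyl triflate with 4-methoxyphenylboronic acid (Pd(PPh3)4, K3PO4, dioxane/H2O, 50 °C) would give the C11b aryl triflate F9, and Et4NOH in dioxane would free the phenol 22.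

**Further compounds**
F1 | step 15 | C12b-(3,5-dimethoxybenzoyl) C11b N-isopropylcarbamate of the core | COc1ccc(cc1)C2=Cc3cc(OC)cc4c3[C@H](c3cc(OC)c(C(=O)c5cc(OC)cc(OC)c5)c(OC(=O)NC(C)C)c32)[C@@H](c2ccc(OC)cc2)O4
F2 | step 15 | C12b-(3,5-dimethoxybenzoyl) C11b phenol of the core | COc1ccc(cc1)C2=Cc3cc(OC)cc4c3[C@H](c3cc(OC)c(C(=O)c5cc(OC)cc(OC)c5)c(O)c32)[C@@H](c2ccc(OC)cc2)O4
F3 | step 15 | C12b-(3,5-dimethoxybenzoyl) C11b 4-methoxybenzyl ether of the core | COc1ccc(cc1)C2=Cc3cc(OC)cc4c3[C@H](c3cc(OC)c(C(=O)c5cc(OC)cc(OC)c5)c(OCc5ccc(OC)cc5)c32)[C@@H](c2ccc(OC)cc2)O4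
F4 | step 15 | hydrazone of F3 | COc1ccc(cc1)C2=Cc3cc(OC)cc4c3[C@H](c3cc(OC)c(C(=NN)c5cc(OC)cc(OC)c5)c(OCc5ccc(OC)cc5)c32)[C@@H](c2ccc(OC)cc2)O4
F5 | step 15 | diazo compound from F4 | COc1ccc(cc1)C2=Cc3cc(OC)cc4c3[C@H](c3cc(OC)c(C(=[N+]=[N-])c5cc(OC)cc(OC)c5)c(OCc5ccc(OC)cc5)c32)[C@@H](c2ccc(OC)cc2)O4
F6 | step 15 | (7bS,8bS,7cS,8cR) heptamethyl ether of the target, cis at C7c/C8c | COc1ccc(cc1)C2=Cc3cc(OC)cc4c3[C@H](c3cc(OC)c5c(c32)O[C@H](c2ccc(OC)cc2)[C@@H]5c2cc(OC)cc(OC)c2)[C@@H](c2ccc(OC)cc2)O4
F7 | step 6 | racemic cis-4-bromo-3-(3,5-dimethoxyphenyl)-6-methoxy-2-(4-methoxyphenyl)-2,3-dihydro-1-benzofuran | Brc1cc(OC)cc2c1[C@H](c1cc(OC)cc(OC)c1)[C@H](c1ccc(OC)cc1)O2.Brc1cc(OC)cc2c1[C@@H](c1cc(OC)cc(OC)c1)[C@@H](c1ccc(OC)cc1)O2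
F8 | step 11 | C7a enol triflate C11b aryl triflate of the tetracycle | FC(F)(F)S(=O)(=O)OC2=Cc3cc(OC)cc4c3[C@H](c3cc(OC)cc(OS(=O)(=O)C(F)(F)F)c32)[C@@H](c2ccc(OC)cc2)O4
F9 | step 11 | C11b aryl triflate of core phenol 22 | COc1ccc(cc1)C2=Cc3cc(OC)cc4c3[C@H](c3cc(OC)cc(OS(=O)(=O)C(F)(F)F)c32)[C@@H](c2ccc(OC)cc2)O4
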